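**Retrosynthetic overview**
1. Last step: one global hydrogenation converts a tetra-O-benzyl, stilbene-containing diarylcarbinol into the target (four OBn to OH, bridging CH(OH) to CH2, CH=CH to CH2CH2).
2. Key disconnection: the two carbon substituents on the adjacent ring A carbons C4 (bridging carbon) and C5 (ArCH2CH2) are cut together. This gives a C4≡C5 aryne, the homobenzylic Grignard reagent of ring C (C5–CH2 bond) and the ring B/ring D aldehyde (C4–CH bond).
3. Enabling feature: ring A carries C1 OMe, C2 H, C3 OH, C4 bridging CH2, C5 CH2CH2-ring C and C6 H. The two carbon substituents are vicinal and C4 sits next to the C3 oxygen, so a 3-alkoxyaryne takes the nucleophile at C5 and leaves the carbanion at C4. C4 is also the carbon between the two oxygenated carbons of symmetric 5-methoxyresorcinol (C3–O is kept, C5–O becomes the leaving group), which fixes the position of the triple bond.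
4. Fragments: the aldehyde comes from a Heck coupling of 2-benzyloxy-4-bromo-6-methoxybenzaldehyde with 4-benzyloxy-3-methoxystyrene. The Grignard reagent comes from homovanillyl alcohol.
5. No ring is constructed, since all four benzene rings (A, B, C, D) are bought. Assembly order: D to B (Heck), then C, A and B together in the key step.

Key step: step 10

Remark: the target is achiral, and the E-alkene and the racemic carbinol centre that appear on the way are both erased in the last step. The four starting materials are taken to be catalogue chemicals.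

**Route**

Step 1
Reactants: 1 homovanillyl alcohol [4-(2-hydroxyethyl)-2-methoxyphenol]
Product: 2 2-[4-(benzyloxy)-3-methoxyphenyl]ethanol
Conditions: BnBr (1.1 equiv), K2CO3, acetone, reflux
Reagents that add atoms: benzyl bromide, BrCc1ccccc1
Why: Williamson ether synthesis in which K2CO3 ionises only the phenol and not the primary alcohol, so benzylation should be selective for the aryl oxygen.

Step 2
Reactants: 2 2-[4-(benzyloxy)-3-methoxyphenyl]ethanol
Product: 3 1-(benzyloxy)-4-(2-bromoethyl)-2-methoxybenzene
Conditions: CBr4, PPh3, CH2Cl2, 0 °C to rt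
Reagents that add atoms: carbon tetrabromide, BrC(Br)(Br)Br
Why: Appel reaction, in which the primary alcohol is activated as an alkoxyphosphonium ion and displaced by bromide (SN2) under neutral conditions that leave both aryl ethers untouched.

Step 3
Reactants: 3 1-(benzyloxy)-4-(2-bromoethyl)-2-methoxybenzene
Product: 4 2-[4-(benzyloxy)-3-methoxyphenyl]ethylmagnesium bromide (titrated THF stock solution)
Conditions: Mg turnings (crystal of I2 as activator), THF, slow addition, 35–40 °C
Reagents that add atoms: magnesium, [Mg]
Why: Classical Grignard formation by magnesium insertion into a primary C–Br bond, where slow addition of dilute bromide should hold back Wurtz dimerisation and the aryl ethers are inert to the reagent.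

Step 4
Reactants: 5 5-methoxyresorcinol (5-methoxybenzene-1,3-diol)
Product: 6 2-iodo-5-methoxybenzene-1,3-diol
Conditions: I2 (1.0 equiv), NaHCO3 (1.1 equiv), H2O–THF, 0 °C
Reagents that add atoms: iodine, [I][I]
Why: Electrophilic aromatic iodination of the resorcinol monoanion in aqueous hydrogencarbonate, the reaction type that places iodine on the carbon between the two hydroxyl groups of resorcinols (here also para to OMe), with one equivalent of I2 at 0 °C to limit polyiodination.

Step 5
Reactants: 6 2-iodo-5-methoxybenzene-1,3-diol
Product: 7 3-(benzyloxy)-2-iodo-5-methoxyphenol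
Conditions: BnBr (0.95 equiv), K2CO3 (1.0 equiv), DMF, rt
Reagents that add atoms: benzyl bromide, BrCc1ccccc1
Why: Williamson monoalkylation of a symmetric diol whose two hydroxyls are equivalent, so only one mono-ether can form, substoichiometric BnBr limits the dibenzyl ether, and unreacted 6 can be recovered and recycled.

Step 6
Reactants: 7 3-(benzyloxy)-2-iodo-5-methoxyphenol
Product: 8 3-(benzyloxy)-2-iodo-5-methoxyphenyl 4-chlorobenzenesulfonate
Conditions: 4-ClC6H4SO2Cl, Et3N, cat. DMAP, CH2Cl2, 0 °C to rt
Reagents that add atoms: 4-chlorobenzenesulfonyl chloride, O=S(=O)(Cl)c1ccc(Cl)cc1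
Why: O-sulfonylation of a phenol, with the arenesulfonate chosen over a triflate because its ortho-magnesiated form should survive at −78 °C and eliminate only on warming, which allows staged addition in step 10.

Step 7
Reactants: 9 4-bromo-2,6-dimethoxybenzaldehyde
Product: 10 4-bromo-2-hydroxy-6-methoxybenzaldehyde
Conditions: BCl3 (1.1 equiv), CH2Cl2, −78 to 0 °C; aqueous work-up
Reagents that add atoms: none
Why: Chelation-directed Lewis acid cleavage of an aryl methyl ether, in which BCl3 bound to the formyl oxygen cleaves one of the two equivalent ortho OMe groups and the resulting six-membered boron chelate should protect the second one.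

Step 8
Reactants: 10 4-bromo-2-hydroxy-6-methoxybenzaldehyde
Product: 11 2-(benzyloxy)-4-bromo-6-methoxybenzaldehyde
Conditions: BnBr (1.2 equiv), K2CO3, DMF, 50 °C
Reagents that add atoms: benzyl bromide, BrCc1ccccc1
Why: Williamson ether synthesis, where the hydrogen-bonded ortho-hydroxy aldehyde needs the polar solvent and gentle heating and no other site in the molecule can be alkylated.

Step 9
Reactants: 11 2-(benzyloxy)-4-bromo-6-methoxybenzaldehyde; 12 4-benzyloxy-3-methoxystyrene [1-(benzyloxy)-4-ethenyl-2-methoxybenzene]
Product: 13 2-(benzyloxy)-4-{(E)-2-[4-(benzyloxy)-3-methoxyphenyl]ethenyl}-6-methoxybenzaldehyde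
Conditions: Pd(OAc)2 (3 mol%), P(o-tol)3 (9 mol%), Et3N, DMF, 100 °C
Reagents that add atoms: none
Why: Mizoroki–Heck reaction, in which the C–Br bond para to the formyl group should add readily to zerovalent palladium and terminal arylation followed by syn β-hydride elimination gives the E-stilbene, whose geometry is irrelevant because step 11 saturates it.

Step 10
Reactants: 8 3-(benzyloxy)-2-iodo-5-methoxyphenyl 4-chlorobenzenesulfonate; 4 2-[4-(benzyloxy)-3-methoxyphenyl]ethylmagnesium bromide; 13 2-(benzyloxy)-4-{(E)-2-[4-(benzyloxy)-3-methoxyphenyl]ethenyl}-6-methoxybenzaldehyde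
Product: 17 racemic [2-(benzyloxy)-6-{2-[4-(benzyloxy)-3-methoxyphenyl]ethyl}-4-methoxyphenyl][2-(benzyloxy)-4-{(E)-2-[4-(benzyloxy)-3-methoxyphenyl]ethenyl}-6-methoxyphenyl]methanol, via magnesiated aryl sulfonate 14 (not isolated), via 3-benzyloxy-5-methoxybenzyne 15 (not isolated), via ring A arylmagnesium bromide 16 (not isolated)
Conditions: 8 (1.3 equiv), iPrMgCl (1.3 equiv), THF, −78 °C, 30 min; then 4 (1.25 equiv), −78 to 0 °C; then 13 (1.0 equiv), −40 °C to rt; sat. aq. NH4Cl
Reagents that add atoms: none
Why: Iodine–magnesium exchange at C4 of 8 gives 14, which should persist at −78 °C and on warming expel chloromagnesium 4-chlorobenzenesulfonate from C5 to unveil the C4≡C5 aryne 15 in the presence of Grignard reagent 4. The homobenzylic carbon of 4 adds at C5 and forms the aryl–CH2 bond, because the σ-withdrawing C3 benzyloxy group distorts the aryne so that C5 is the more linear and electrophilic terminus, places the developing carbanion at C4 next to oxygen where magnesium is chelated, and leaves C5 flanked only by C6–H. The arylmagnesium 16 is then intercepted at C4 by 1,2-addition to the non-enolisable aldehyde 13, so both vicinal carbon substituents of ring A and the whole carbon skeleton are set in one flask. The closest known reaction type is the three-component aryne coupling (carbomagnesiation of a 3-alkoxybenzyne by a Grignard reagent followed by aldehyde trapping), combined with aryne release from 2-magnesiated aryl sulfonates. No ring is closed, and the only new stereocentre, the carbinol carbon, forms as a racemate without consequence because step 11 removes it. The step needs regioselectivity, secured by the C3 oxygen and by the unambiguous iodine/sulfonate placement, and chemoselectivity among the organomagnesium species, secured by staged addition, by the hindrance of 14 towards self-addition, and by keeping 4 slightly below 8 so that no alkyl Grignard reagent remains when 13 is added.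

Step 11
Reactants: 17 racemic tetra-O-benzyl diarylcarbinol
Product: 18 target, 2-{[2-hydroxy-4-[2-(4-hydroxy-3-methoxyphenyl)ethyl]-6-methoxyphenyl]methyl}-3-[2-(4-hydroxy-3-methoxyphenyl)ethyl]-5-methoxyphenol
Conditions: H2 (3–4 bar), 10% Pd/C, EtOAc–EtOH–AcOH, rt
Reagents that add atoms: none
Why: Catalytic hydrogenation and hydrogenolysis over Pd/C should saturate the stilbene, cleave the four benzyl ethers and reduce the electron-rich doubly benzylic carbinol (which after debenzylation loses water under the mild acid to an ortho-quinone methide) to the CH2 bridge, erasing the alkene geometry and the racemic centre to leave the achiral target.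

**Compound list**
1 | homovanillyl alcohol, 4-(2-hydroxyethyl)-2-methoxyphenol | COc1cc(CCO)ccc1O | starting material
2 | 2-[4-(benzyloxy)-3-methoxyphenyl]ethanol | COc1cc(CCO)ccc1OCc1ccccc1 | intermediate
3 | 1-(benzyloxy)-4-(2-bromoethyl)-2-methoxybenzene | COc1cc(CCBr)ccc1OCc1ccccc1 | intermediate
4 | 2-[4-(benzyloxy)-3-methoxyphenyl]ethylmagnesium bromide | COc1cc(CC[Mg]Br)ccc1OCc1ccccc1 | intermediate
5 | 5-methoxyresorcinol | COc1cc(O)cc(O)c1 | starting material
6 | 2-iodo-5-methoxybenzene-1,3-diol | COc1cc(O)c(I)c(O)c1 | intermediate
7 | 3-(benzyloxy)-2-iodo-5-methoxyphenol | COc1cc(O)c(I)c(OCc2ccccc2)c1 | intermediate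
8 | 3-(benzyloxy)-2-iodo-5-methoxyphenyl 4-chlorobenzenesulfonate | COc1cc(OCc2ccccc2)c(I)c(OS(=O)(=O)c2ccc(Cl)cc2)c1 | intermediate
9 | 4-bromo-2,6-dimethoxybenzaldehyde | COc1cc(Br)cc(OC)c1C=O | starting material
10 | 4-bromo-2-hydroxy-6-methoxybenzaldehyde | COc1cc(Br)cc(O)c1C=O | intermediate
11 | 2-(benzyloxy)-4-bromo-6-methoxybenzaldehyde | COc1cc(Br)cc(OCc2ccccc2)c1C=O | intermediate
12 | 4-benzyloxy-3-methoxystyrene | C=Cc1ccc(OCc2ccccc2)c(OC)c1 | starting material
13 | 2-(benzyloxy)-4-{(E)-2-[4-(benzyloxy)-3-methoxyphenyl]ethenyl}-6-methoxybenzaldehyde | COc1cc(/C=C/c2ccc(OCc3ccccc3)c(OC)c2)cc(OCc2ccccc2)c1C=O | intermediate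
14 | [2-(benzyloxy)-6-(4-chlorobenzenesulfonyloxy)-4-methoxyphenyl]magnesium chloride | COc1cc(OCc2ccccc2)c([Mg]Cl)c(OS(=O)(=O)c2ccc(Cl)cc2)c1 | intermediate
15 | 3-benzyloxy-5-methoxybenzyne (1,2-didehydro-3-benzyloxy-5-methoxybenzene) | COC1=CC#CC(OCc2ccccc2)=C1 | intermediate
16 | [2-(benzyloxy)-6-{2-[4-(benzyloxy)-3-methoxyphenyl]ethyl}-4-methoxyphenyl]magnesium bromide | COc1cc(OCc2ccccc2)c([Mg]Br)c(CCc2ccc(OCc3ccccc3)c(OC)c2)c1 | intermediate
17 | racemic [2-(benzyloxy)-6-{2-[4-(benzyloxy)-3-methoxyphenyl]ethyl}-4-methoxyphenyl][2-(benzyloxy)-4-{(E)-2-[4-(benzyloxy)-3-methoxyphenyl]ethenyl}-6-methoxyphenyl]methanol | COc1cc(OCc2ccccc2)c(C(O)c2c(OCc3ccccc3)cc(/C=C/c3ccc(OCc4ccccc4)c(OC)c3)cc2OC)c(CCc2ccc(OCc3ccccc3)c(OC)c2)c1 | intermediate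
18 | 2-{[2-hydroxy-4-[2-(4-hydroxy-3-methoxyphenyl)ethyl]-6-methoxyphenyl]methyl}-3-[2-(4-hydroxy-3-methoxyphenyl)ethyl]-5-methoxyphenol | COc1cc(O)c(Cc2c(O)cc(CCc3ccc(O)c(OC)c3)cc2OC)c(CCc2ccc(O)c(OC)c2)c1 | target

**Step count and risks**

Total step count: 11.
Longest linear sequence: 5 steps. Each of the three branches (steps 1–3, 4–6 and 7–9) has three steps and is followed by steps 10 and 11.

Steps most likely to fail:

1. **Step 10.**
   - What may go wrong: residual alkyl Grignard reagent may consume the aldehyde. The doubly ortho-substituted arylmagnesium may add too slowly to the doubly ortho-substituted aldehyde and simply be protonated on work-up. The magnesiated sulfonate may also add to the aryne in competition with the alkyl Grignard reagent.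
   - Fallback: it sets out from 8 and 4 and comes back at 17, and it separates the two bond formations. The aryne carbomagnesiation is run alone (iPrMgCl, THF, −78 °C; then 4, warming to 0 °C). Arylmagnesium 16 is quenched with I2 to give the isolable 1-(benzyloxy)-3-{2-[4-(benzyloxy)-3-methoxyphenyl]ethyl}-2-iodo-5-methoxybenzene F1, which chromatography frees from all alkyl-derived material.
   - Iodine–lithium exchange (n-BuLi, THF, −78 °C) then gives the more reactive [2-(benzyloxy)-6-{2-[4-(benzyloxy)-3-methoxyphenyl]ethyl}-4-methoxyphenyl]lithium F2. This is added to 13 at −78 °C, with no other organometallic present, to give 17.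

2. **Step 4.**
   - What may go wrong: iodination may occur at a carbon between OH and OMe, polyiodination may set in, or iodine may migrate during acidic handling.
   - Fallback: it sets out from 5 and comes back at 6, and it replaces electrophilic substitution by directed ortho-metalation. Both phenols are protected (MOMCl, iPr2NEt, CH2Cl2) to give 1-methoxy-3,5-bis(methoxymethoxy)benzene F3.
   - n-BuLi (THF, 0 °C) deprotonates the carbon between the two cooperating OMOM groups to give [4-methoxy-2,6-bis(methoxymethoxy)phenyl]lithium F4. I2 converts this into 2-iodo-5-methoxy-1,3-bis(methoxymethoxy)benzene F5, and brief treatment with HCl in MeOH at rt removes both acetals to give 6.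

3. **Step 11.**
   - What may go wrong: hydrogenolysis of the benzhydrylic C–O bond may stall after debenzylation. The ortho-quinone methide formed by loss of water may be trapped by the alcohol solvent or by a phenol (oligomerisation). Acid may also fragment the electron-rich carbinol.
   - Fallback: it sets out from 17 and comes back at 18, and it removes the oxygen ionically while all phenols are still masked. Et3SiH and CF3CO2H (CH2Cl2, −40 to 0 °C) reduce the stabilised diarylmethyl cation to 1-(benzyloxy)-2-{[2-(benzyloxy)-4-{(E)-2-[4-(benzyloxy)-3-methoxyphenyl]ethenyl}-6-methoxyphenyl]methyl}-3-{2-[4-(benzyloxy)-3-methoxyphenyl]ethyl}-5-methoxybenzene F6.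
   - A plain neutral hydrogenation (H2, 10% Pd/C, EtOAc–EtOH, rt) then has only the alkene and the four benzyl ethers left to deal with and gives 18.

**Further compounds**
F1 | step 10 | 1-(benzyloxy)-3-{2-[4-(benzyloxy)-3-methoxyphenyl]ethyl}-2-iodo-5-methoxybenzene | COc1cc(OCc2ccccc2)c(I)c(CCc2ccc(OCc3ccccc3)c(OC)c2)c1
F2 | step 10 | [2-(benzyloxy)-6-{2-[4-(benzyloxy)-3-methoxyphenyl]ethyl}-4-methoxyphenyl]lithium | COc1cc(OCc2ccccc2)c([Li])c(CCc2ccc(OCc3ccccc3)c(OC)c2)c1
F3 | step 4 | 1-methoxy-3,5-bis(methoxymethoxy)benzene | COCOc1cc(OC)cc(OCOC)c1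
F4 | step 4 | [4-methoxy-2,6-bis(methoxymethoxy)phenyl]lithium | COCOc1cc(OC)cc(OCOC)c1[Li]
F5 | step 4 | 2-iodo-5-methoxy-1,3-bis(methoxymethoxy)benzene | COCOc1cc(OC)cc(OCOC)c1I
F6 | step 11 | 1-(benzyloxy)-2-{[2-(benzyloxy)-4-{(E)-2-[4-(benzyloxy)-3-methoxyphenyl]ethenyl}-6-methoxyphenyl]methyl}-3-{2-[4-(benzyloxy)-3-methoxyphenyl]ethyl}-5-methoxybenzene | COc1cc(OCc2ccccc2)c(Cc2c(OCc3ccccc3)cc(/C=C/c3ccc(OCc4ccccc4)c(OC)c3)cc2OC)c(CCc2ccc(OCc3ccccc3)c(OC)c2)c1
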